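**Retrosynthetic overview**

1. The target is an oxolane, numbered O1, C2 (3,4,5-trimethoxyphenyl), C3 (CH2OH), C4 ((S)-CH(OH)-3,4-dimethoxyphenyl), C5. The free alcohols come last, by ester reduction and desilylation.
2. The key disconnection is C2–C3. The strategy rests on the C2–H bond, which is benzylic to the trimethoxyphenyl ring, α to O1, and five atoms from C3 (C3–C4–C5–O1–C2). A rhodium carbene at C3, made from an α-diazo methyl ester, inserts into it.
3. The diazo ester comes from the methyl ester by C3 benzoylation and deacylative diazo transfer. The ester comes from an allyl group by oxidative cleavage, oxidation and methylation.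
4. The O1–C5 ether comes from a primary alcohol and 3,4,5-trimethoxybenzyl bromide. C4 and the carbinol carbon come from an Evans syn aldol of (S)-4-benzyl-3-(pent-4-enoyl)oxazolidinone with veratraldehyde.
5. Ring order: a single ring, the oxolane, closed in step 12.

Key step: step 12

Assumption (chemistry): the oxolane numbering above is used for the open-chain precursors as well, and TBS stands for tert-butyldimethylsilyl. The insertion is taken to give the 2,3-trans ester, the arrangement that is also thermodynamically preferred at C3.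

**Route**

Step 1
Reactants: 1 4-pentenoic acid; 2 (S)-4-benzyl-1,3-oxazolidin-2-one
Product: 4 (S)-4-benzyl-3-(pent-4-enoyl)-1,3-oxazolidin-2-one, via mixed pivalic anhydride 3 (not isolated)
Conditions: PivCl, Et3N, THF, −20 °C; then 2, LiCl, −20 °C → rt
Reagents that add atoms: none
Why: N-acylation of the oxazolidinone through the mixed pivalic anhydride (LiCl-promoted acyl transfer) should attach the auxiliary at the unhindered pentenoyl carbonyl without a strong base.

Step 2
Reactants: 4 (S)-4-benzyl-3-(pent-4-enoyl)-1,3-oxazolidin-2-one; 5 3,4-dimethoxybenzaldehyde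
Product: 8 (4S)-4-benzyl-3-[(2S)-2-[(S)-(3,4-dimethoxyphenyl)(hydroxy)methyl]pent-4-enoyl]-1,3-oxazolidin-2-one, via Z-dibutylboron enolate 6 (not isolated), via dibutylboron aldolate 7 (not isolated)
Conditions: Bu2BOTf, iPr2NEt, CH2Cl2, 0 °C; then 5, −78 → 0 °C; then pH 7 buffer, MeOH, 30% H2O2, 0 °C
Reagents that add atoms: none
Why: Evans syn aldol, in which the Z-boron enolate reacts through a Zimmerman–Traxler chair on the face opposite the benzyl group of the auxiliary, should set both C4 and the carbinol carbon (2S and S in 8).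

Step 3
Reactants: 8 (4S)-4-benzyl-3-[(2S)-2-[(S)-(3,4-dimethoxyphenyl)(hydroxy)methyl]pent-4-enoyl]-1,3-oxazolidin-2-one
Product: 9 (4S)-4-benzyl-3-[(2S)-2-[(S)-(TBSO)(3,4-dimethoxyphenyl)methyl]pent-4-enoyl]-1,3-oxazolidin-2-one
Conditions: TBSOTf, 2,6-lutidine, CH2Cl2, 0 °C
Reagents that add atoms: tert-butyldimethylsilyl triflate, CC(C)(C)[Si](C)(C)OS(=O)(=O)C(F)(F)F
Why: Silylation of the secondary benzylic alcohol with a silyl triflate and a hindered base should be fast enough to outrun retro-aldol and masks the hydroxyl against O–H insertion in step 12.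

Step 4
Reactants: 9 (4S)-4-benzyl-3-[(2S)-2-[(S)-(TBSO)(3,4-dimethoxyphenyl)methyl]pent-4-enoyl]-1,3-oxazolidin-2-one
Product: 10 (2R)-2-[(S)-(TBSO)(3,4-dimethoxyphenyl)methyl]pent-4-en-1-ol
Conditions: LiBH4, MeOH (1 equiv), THF, 0 °C
Reagents that add atoms: none
Why: Reductive cleavage of the N-acyl oxazolidinone by borohydride attack at the exocyclic carbonyl should release the primary alcohol (future C5–O1) and the recoverable auxiliary without touching the silyl ether or the alkene.

Step 5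
Reactants: 11 3,4,5-trimethoxybenzyl alcohol
Product: 12 3,4,5-trimethoxybenzyl bromide
Conditions: PBr3, CH2Cl2, 0 °C
Reagents that add atoms: phosphorus tribromide, BrP(Br)Br
Why: Bromination of a benzylic alcohol with PBr3 (bromide displacement of the phosphite ester) should give the alkylating agent, which is used fresh.

Step 6
Reactants: 10 (2R)-2-[(S)-(TBSO)(3,4-dimethoxyphenyl)methyl]pent-4-en-1-ol; 12 3,4,5-trimethoxybenzyl bromide
Product: 13 tert-butyl{[(1S,2R)-1-(3,4-dimethoxyphenyl)-2-[(3,4,5-trimethoxybenzyloxy)methyl]pent-4-en-1-yl]oxy}dimethylsilane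
Conditions: Ag2O, 4 Å MS, CH2Cl2, rt, dark
Reagents that add atoms: none
Why: Ag2O-mediated Williamson-type etherification, in which silver activates the benzylic bromide toward the neutral primary alcohol, should form the ether without a free alkoxide and so avoid 1,3 oxygen-to-oxygen silyl migration.

Step 7
Reactants: 13 tert-butyl{[(1S,2R)-1-(3,4-dimethoxyphenyl)-2-[(3,4,5-trimethoxybenzyloxy)methyl]pent-4-en-1-yl]oxy}dimethylsilane
Product: 15 (3R,4S)-4-(TBSO)-4-(3,4-dimethoxyphenyl)-3-[(3,4,5-trimethoxybenzyloxy)methyl]butanal, via vicinal diol 14 (not isolated)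
Conditions: OsO4 (2 mol %), NaIO4, 2,6-lutidine, dioxane/H2O (3:1), rt
Reagents that add atoms: osmium tetroxide, O=[Os](=O)(=O)=O (oxygen carrier); sodium periodate, [Na+].[O-][I](=O)(=O)=O (terminal oxidant)
Why: Lemieux–Johnson oxidation (dihydroxylation, then periodate glycol cleavage) should shorten the allyl group to the aldehyde, with both oxidants inert toward the methoxy arenes and the benzylic ethers.

Step 8
Reactants: 15 (3R,4S)-4-(TBSO)-4-(3,4-dimethoxyphenyl)-3-[(3,4,5-trimethoxybenzyloxy)methyl]butanal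
Product: 16 (3R,4S)-4-(TBSO)-4-(3,4-dimethoxyphenyl)-3-[(3,4,5-trimethoxybenzyloxy)methyl]butanoic acid
Conditions: NaClO2, NaH2PO4, 2-methyl-2-butene, t-BuOH/H2O, rt
Reagents that add atoms: sodium chlorite, [Na+].[O-]Cl=O
Why: Pinnick oxidation should convert the aldehyde into the acid, with 2-methyl-2-butene scavenging HOCl so that the electron-rich rings are not chlorinated.

Step 9
Reactants: 16 (3R,4S)-4-(TBSO)-4-(3,4-dimethoxyphenyl)-3-[(3,4,5-trimethoxybenzyloxy)methyl]butanoic acid
Product: 17 methyl (3R,4S)-4-(TBSO)-4-(3,4-dimethoxyphenyl)-3-[(3,4,5-trimethoxybenzyloxy)methyl]butanoate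
Conditions: MeI, K2CO3, DMF, rt
Reagents that add atoms: iodomethane, CI
Why: O-Alkylation of the carboxylate (SN2 on MeI) should give the methyl ester under mild base that leaves the silyl ether intact.

Step 10
Reactants: 17 methyl (3R,4S)-4-(TBSO)-4-(3,4-dimethoxyphenyl)-3-[(3,4,5-trimethoxybenzyloxy)methyl]butanoate
Product: 18 methyl (3R,4S)-2-benzoyl-4-(TBSO)-4-(3,4-dimethoxyphenyl)-3-[(3,4,5-trimethoxybenzyloxy)methyl]butanoate (C2 epimers)
Conditions: NaH, PhCO2Me, DME, reflux
Reagents that add atoms: methyl benzoate, COC(=O)c1ccccc1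
Why: Crossed Claisen condensation of the ester enolate with non-enolisable methyl benzoate should place the benzoyl activating group on C3, driven by formation of the stabilised β-keto ester enolate (the new centre is lost in step 11).

Step 11
Reactants: 18 methyl (3R,4S)-2-benzoyl-4-(TBSO)-4-(3,4-dimethoxyphenyl)-3-[(3,4,5-trimethoxybenzyloxy)methyl]butanoate
Product: 19 methyl (3R,4S)-2-diazo-4-(TBSO)-4-(3,4-dimethoxyphenyl)-3-[(3,4,5-trimethoxybenzyloxy)methyl]butanoate
Conditions: p-ABSA, DBU, CH2Cl2, 0 °C → rt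
Reagents that add atoms: 4-acetamidobenzenesulfonyl azide, CC(=O)Nc1ccc(cc1)S(=O)(=O)N=[N+]=[N-]
Why: Regitz deacylative diazo transfer, in which the β-keto ester enolate attacks the sulfonyl azide and the adduct fragments with loss of the N-benzoyl sulfonamide, should leave the α-diazo ester.

Step 12
Reactants: 19 methyl (3R,4S)-2-diazo-4-(TBSO)-4-(3,4-dimethoxyphenyl)-3-[(3,4,5-trimethoxybenzyloxy)methyl]butanoate
Product: 20 methyl (2R,3R,4R)-4-[(S)-(TBSO)(3,4-dimethoxyphenyl)methyl]-2-(3,4,5-trimethoxyphenyl)oxolane-3-carboxylate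
Conditions: Rh2(O2CCPh3)4 (1 mol %), CH2Cl2, −78 °C → rt, slow addition of 19
Reagents that add atoms: none
Why: Rh2(O2CCPh3)4 should expel N2 from 19 to give an electrophilic rhodium carbene at C3, which inserts into the benzylic ether C2–H bond through a concerted, asynchronous three-centre transition state with hydride-transfer character; the closest known reaction type is the dirhodium-catalysed intramolecular 1,5 C–H insertion of α-alkyl-α-diazo esters into ether α-C–H bonds, which gives tetrahydrofuran-3-carboxylates. The oxolane closes by 1,5 C–H insertion, forming the C2–C3 bond. C2 is controlled by the C4 stereocentre, because the silyloxybenzyl group on C4 and the trimethoxyphenyl group on C2 should both sit pseudo-equatorial, which makes them cis and gives (2R). C3 should form with the ester pseudo-equatorial and trans to both neighbours, which is also the thermodynamic arrangement, so any C3 epimer should converge on 20 on exposure to NaOMe in MeOH. The step needs insertion to beat 1,2-hydride migration from C4–H and carbene attack on the dimethoxyphenyl ring: C2–H is activated by O1 and the electron-rich aryl group, C4–H is deactivated by two flanking oxygen-bearing carbons, and the bulky triphenylacetate ligands at low temperature disfavour hydride migration and approach to the hindered ring.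

Step 13
Reactants: 20 methyl (2R,3R,4R)-4-[(S)-(TBSO)(3,4-dimethoxyphenyl)methyl]-2-(3,4,5-trimethoxyphenyl)oxolane-3-carboxylate
Product: 21 [(2R,3S,4R)-4-[(S)-(TBSO)(3,4-dimethoxyphenyl)methyl]-2-(3,4,5-trimethoxyphenyl)oxolan-3-yl]methanol
Conditions: LiAlH4, THF, 0 °C
Reagents that add atoms: none
Why: Hydride reduction of the methyl ester by LiAlH4 should give the C3 hydroxymethyl group, after which C3 is no longer epimerisable, while the silyl ether and the benzylic ethers are left alone.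

Step 14
Reactants: 21 [(2R,3S,4R)-4-[(S)-(TBSO)(3,4-dimethoxyphenyl)methyl]-2-(3,4,5-trimethoxyphenyl)oxolan-3-yl]methanol
Product: 22 [(2R,3S,4R)-4-[(S)-(3,4-dimethoxyphenyl)(hydroxy)methyl]-2-(3,4,5-trimethoxyphenyl)oxolan-3-yl]methanol (CNP0172668.1)
Conditions: Bu4NF, THF, 0 °C → rt
Reagents that add atoms: none
Why: Fluoride-mediated desilylation should free the benzylic alcohol under non-acidic conditions, which avoids ionisation of the two electron-rich benzylic C–O bonds.

**Compound list**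

1 | 4-pentenoic acid | C=CCCC(=O)O | starting material
2 | (S)-4-benzyl-1,3-oxazolidin-2-one | O=C1N[C@@H](Cc2ccccc2)CO1 | starting material
3 | pivalic 4-pentenoic mixed anhydride (formed in the flask) | C=CCCC(=O)OC(=O)C(C)(C)C | intermediate
4 | (S)-4-benzyl-3-(pent-4-enoyl)-1,3-oxazolidin-2-one | C=CCCC(=O)N1[C@@H](Cc2ccccc2)COC1=O | intermediate
5 | 3,4-dimethoxybenzaldehyde (veratraldehyde) | COc1ccc(C=O)cc1OC | starting material
6 | (4S)-4-benzyl-3-[(1Z)-1-(dibutylboryloxy)penta-1,4-dien-1-yl]-1,3-oxazolidin-2-one (Z-boron enolate, formed in the flask) | C=CC/C=C(\OB(CCCC)CCCC)N1[C@@H](Cc2ccccc2)COC1=O | intermediate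
7 | O-dibutylboryl derivative of 8 (boron aldolate, formed in the flask) | C=CC[C@@H]([C@H](OB(CCCC)CCCC)c1ccc(OC)c(OC)c1)C(=O)N1[C@@H](Cc2ccccc2)COC1=O | intermediate
8 | (4S)-4-benzyl-3-[(2S)-2-[(S)-(3,4-dimethoxyphenyl)(hydroxy)methyl]pent-4-enoyl]-1,3-oxazolidin-2-one | C=CC[C@@H]([C@H](O)c1ccc(OC)c(OC)c1)C(=O)N1[C@@H](Cc2ccccc2)COC1=O | intermediate
9 | (4S)-4-benzyl-3-[(2S)-2-[(S)-(tert-butyldimethylsilyloxy)(3,4-dimethoxyphenyl)methyl]pent-4-enoyl]-1,3-oxazolidin-2-one | C=CC[C@@H]([C@H](O[Si](C)(C)C(C)(C)C)c1ccc(OC)c(OC)c1)C(=O)N1[C@@H](Cc2ccccc2)COC1=O | intermediate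
10 | (2R)-2-[(S)-(tert-butyldimethylsilyloxy)(3,4-dimethoxyphenyl)methyl]pent-4-en-1-ol | C=CC[C@@H]([C@H](O[Si](C)(C)C(C)(C)C)c1ccc(OC)c(OC)c1)CO | intermediate
11 | 3,4,5-trimethoxybenzyl alcohol | COc1cc(CO)cc(OC)c1OC | starting material
12 | 3,4,5-trimethoxybenzyl bromide | COc1cc(CBr)cc(OC)c1OC | intermediate
13 | tert-butyl{[(1S,2R)-1-(3,4-dimethoxyphenyl)-2-[(3,4,5-trimethoxybenzyloxy)methyl]pent-4-en-1-yl]oxy}dimethylsilane | C=CC[C@@H]([C@H](O[Si](C)(C)C(C)(C)C)c1ccc(OC)c(OC)c1)COCc1cc(OC)c(OC)c(OC)c1 | intermediate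
14 | (4R,5S)-5-(tert-butyldimethylsilyloxy)-5-(3,4-dimethoxyphenyl)-4-[(3,4,5-trimethoxybenzyloxy)methyl]pentane-1,2-diol (C2 epimers, formed in the flask) | OCC(O)C[C@@H]([C@H](O[Si](C)(C)C(C)(C)C)c1ccc(OC)c(OC)c1)COCc1cc(OC)c(OC)c(OC)c1 | intermediate
15 | (3R,4S)-4-(tert-butyldimethylsilyloxy)-4-(3,4-dimethoxyphenyl)-3-[(3,4,5-trimethoxybenzyloxy)methyl]butanal | O=CC[C@@H]([C@H](O[Si](C)(C)C(C)(C)C)c1ccc(OC)c(OC)c1)COCc1cc(OC)c(OC)c(OC)c1 | intermediate
16 | (3R,4S)-4-(tert-butyldimethylsilyloxy)-4-(3,4-dimethoxyphenyl)-3-[(3,4,5-trimethoxybenzyloxy)methyl]butanoic acid | OC(=O)C[C@@H]([C@H](O[Si](C)(C)C(C)(C)C)c1ccc(OC)c(OC)c1)COCc1cc(OC)c(OC)c(OC)c1 | intermediate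
17 | methyl (3R,4S)-4-(tert-butyldimethylsilyloxy)-4-(3,4-dimethoxyphenyl)-3-[(3,4,5-trimethoxybenzyloxy)methyl]butanoate | COC(=O)C[C@@H]([C@H](O[Si](C)(C)C(C)(C)C)c1ccc(OC)c(OC)c1)COCc1cc(OC)c(OC)c(OC)c1 | intermediate
18 | methyl (3R,4S)-2-benzoyl-4-(tert-butyldimethylsilyloxy)-4-(3,4-dimethoxyphenyl)-3-[(3,4,5-trimethoxybenzyloxy)methyl]butanoate (C2 epimers) | COC(=O)C(C(=O)c1ccccc1)[C@@H]([C@H](O[Si](C)(C)C(C)(C)C)c1ccc(OC)c(OC)c1)COCc1cc(OC)c(OC)c(OC)c1 | intermediate
19 | methyl (3R,4S)-2-diazo-4-(tert-butyldimethylsilyloxy)-4-(3,4-dimethoxyphenyl)-3-[(3,4,5-trimethoxybenzyloxy)methyl]butanoate | COC(=O)C(=[N+]=[N-])[C@@H]([C@H](O[Si](C)(C)C(C)(C)C)c1ccc(OC)c(OC)c1)COCc1cc(OC)c(OC)c(OC)c1 | intermediate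
20 | methyl (2R,3R,4R)-4-[(S)-(tert-butyldimethylsilyloxy)(3,4-dimethoxyphenyl)methyl]-2-(3,4,5-trimethoxyphenyl)oxolane-3-carboxylate (all-trans) | COc1ccc([C@@H](O[Si](C)(C)C(C)(C)C)[C@H]2CO[C@@H](c3cc(OC)c(OC)c(OC)c3)[C@@H]2C(=O)OC)cc1OC | intermediate
21 | [(2R,3S,4R)-4-[(S)-(tert-butyldimethylsilyloxy)(3,4-dimethoxyphenyl)methyl]-2-(3,4,5-trimethoxyphenyl)oxolan-3-yl]methanol | COc1ccc([C@@H](O[Si](C)(C)C(C)(C)C)[C@H]2CO[C@@H](c3cc(OC)c(OC)c(OC)c3)[C@@H]2CO)cc1OC | intermediate
22 | [(2R,3S,4R)-4-[(S)-(3,4-dimethoxyphenyl)(hydroxy)methyl]-2-(3,4,5-trimethoxyphenyl)oxolan-3-yl]methanol (CNP0172668.1) | COc1ccc([C@@H](O)[C@H]2CO[C@@H](c3cc(OC)c(OC)c(OC)c3)[C@@H]2CO)cc1OC | target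

**Summary**

Total step count: 14. Longest linear sequence: 13 steps (steps 1–4 and 6–14); step 5 is a one-step side branch.

**Steps most likely to fail**

Step 12 (key step). What may go wrong:
- 1,2-hydride migration from C4 to the carbene carbon, which gives an α,β-unsaturated ester;
- electrophilic attack of the carbene on the dimethoxyphenyl ring;
- insertion through the other diastereotopic benzylic hydrogen, which would place the aryl group trans to the C4 side chain.

Fallback: an ionic construction that forms C2–C3 by a second auxiliary-controlled aldol and O1–C2 by cycloetherification. It sets out from 10 and returns at 21.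
- 10 is acylated (PivCl, pyridine, DMAP cat., CH2Cl2) to the pivalate ester F1.
- OsO4 (cat.)/NaIO4/2,6-lutidine cleavage passes through the vicinal diol F2 to the aldehyde F3.
- NaClO2/NaH2PO4/2-methyl-2-butene oxidation gives the acid F4.
- Coupling with (R)-4-benzyl-1,3-oxazolidin-2-one (DCC, DMAP cat., CH2Cl2) gives the imide F5.
- Enolisation with Bu2BOTf/iPr2NEt gives the Z-boron enolate F6. Addition of 3,4,5-trimethoxybenzaldehyde gives the boron aldolate F7, and oxidative work-up gives the syn aldol adduct F8. In this Evans syn aldol the (R)-auxiliary should fix C3 and C2 in the configuration of 21.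
- LiAlH4 (THF, 0 °C) reduces the imide and the pivalate to the triol F9.
- Brief exposure to camphorsulfonic acid (cat., CH2Cl2, −20 °C) should ionise the free trimethoxybenzylic alcohol. The C5 hydroxyl is the only one that can reach C2 through a five-membered ring, and it should close the oxolane trans to the C3 substituent, giving 21. The conditions must be kept mild enough that the silyl-protected dimethoxybenzylic position does not ionise as well.

Step 10 (with step 11). What may go wrong: incomplete C-acylation of the hindered, β-branched ester enolate, self-condensation of the ester, or loss of the silyl group under hot NaH and methoxide.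

Fallback: electrophilic azidation and diazotisation in place of acyl activation and diazo transfer. It sets out from 17 and returns at 19.
- KN(SiMe3)2 (THF, −78 °C), then 2,4,6-triisopropylbenzenesulfonyl azide and an AcOH quench, gives the α-azido ester F10.
- Zn/NH4Cl (EtOH/H2O) reduces it to the α-amino ester F11.
- Isoamyl nitrite with catalytic AcOH in warm CHCl3 diazotises the amino ester to 19.

Step 6. What may go wrong: slow alkylation of the unactivated primary alcohol, with competing self-alkylation of the electron-rich benzyl bromide, or silyl migration from the secondary to the primary oxygen if base has to be used to force the reaction.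

Fallback: acid-catalysed imidate alkylation with no alkoxide at any stage. It sets out from 11 and 10 and returns at 13.
- 11 with Cl3CCN and DBU (cat., CH2Cl2, 0 °C) gives 3,4,5-trimethoxybenzyl trichloroacetimidate F12.
- F12 and 10 with TfOH (cat.) in Et2O at −20 °C should give 13.

**Further compounds**

F1 | step 12 | (2R)-2-[(S)-(tert-butyldimethylsilyloxy)(3,4-dimethoxyphenyl)methyl]pent-4-en-1-yl pivalate | C=CC[C@@H]([C@H](O[Si](C)(C)C(C)(C)C)c1ccc(OC)c(OC)c1)COC(=O)C(C)(C)C
F2 | step 12 | (2R)-2-[(S)-(tert-butyldimethylsilyloxy)(3,4-dimethoxyphenyl)methyl]-4,5-dihydroxypentyl pivalate (C4 epimers, formed in the flask) | OCC(O)C[C@@H]([C@H](O[Si](C)(C)C(C)(C)C)c1ccc(OC)c(OC)c1)COC(=O)C(C)(C)C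
F3 | step 12 | (2R)-2-[(S)-(tert-butyldimethylsilyloxy)(3,4-dimethoxyphenyl)methyl]-4-oxobutyl pivalate | O=CC[C@@H]([C@H](O[Si](C)(C)C(C)(C)C)c1ccc(OC)c(OC)c1)COC(=O)C(C)(C)C
F4 | step 12 | (3R)-3-[(S)-(tert-butyldimethylsilyloxy)(3,4-dimethoxyphenyl)methyl]-4-(pivaloyloxy)butanoic acid | OC(=O)C[C@@H]([C@H](O[Si](C)(C)C(C)(C)C)c1ccc(OC)c(OC)c1)COC(=O)C(C)(C)C
F5 | step 12 | (4R)-4-benzyl-3-[(3R)-3-[(S)-(tert-butyldimethylsilyloxy)(3,4-dimethoxyphenyl)methyl]-4-(pivaloyloxy)butanoyl]-1,3-oxazolidin-2-one | O=C(C[C@@H]([C@H](O[Si](C)(C)C(C)(C)C)c1ccc(OC)c(OC)c1)COC(=O)C(C)(C)C)N1[C@H](Cc2ccccc2)COC1=O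
F6 | step 12 | Z-dibutylboron enolate of F5 (formed in the flask) | CCCCB(CCCC)O/C(=C\[C@@H]([C@H](O[Si](C)(C)C(C)(C)C)c1ccc(OC)c(OC)c1)COC(=O)C(C)(C)C)N1[C@H](Cc2ccccc2)COC1=O
F7 | step 12 | O-dibutylboryl derivative of F8 (boron aldolate, formed in the flask) | O=C(N1[C@H](Cc2ccccc2)COC1=O)[C@@H]([C@@H](OB(CCCC)CCCC)c1cc(OC)c(OC)c(OC)c1)[C@@H]([C@H](O[Si](C)(C)C(C)(C)C)c1ccc(OC)c(OC)c1)COC(=O)C(C)(C)C
F8 | step 12 | (4R)-4-benzyl-3-[(2R,3R)-2-[(R)-hydroxy(3,4,5-trimethoxyphenyl)methyl]-3-[(S)-(tert-butyldimethylsilyloxy)(3,4-dimethoxyphenyl)methyl]-4-(pivaloyloxy)butanoyl]-1,3-oxazolidin-2-one | O=C(N1[C@H](Cc2ccccc2)COC1=O)[C@@H]([C@@H](O)c1cc(OC)c(OC)c(OC)c1)[C@@H]([C@H](O[Si](C)(C)C(C)(C)C)c1ccc(OC)c(OC)c1)COC(=O)C(C)(C)C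
F9 | step 12 | (2S,3R)-2-[(R)-hydroxy(3,4,5-trimethoxyphenyl)methyl]-3-[(S)-(tert-butyldimethylsilyloxy)(3,4-dimethoxyphenyl)methyl]butane-1,4-diol | OC[C@@H]([C@@H](O)c1cc(OC)c(OC)c(OC)c1)[C@@H]([C@H](O[Si](C)(C)C(C)(C)C)c1ccc(OC)c(OC)c1)CO
F10 | step 10 | methyl (3R,4S)-2-azido-4-(tert-butyldimethylsilyloxy)-4-(3,4-dimethoxyphenyl)-3-[(3,4,5-trimethoxybenzyloxy)methyl]butanoate (C2 epimers) | COC(=O)C(N=[N+]=[N-])[C@@H]([C@H](O[Si](C)(C)C(C)(C)C)c1ccc(OC)c(OC)c1)COCc1cc(OC)c(OC)c(OC)c1
F11 | step 10 | methyl (3R,4S)-2-amino-4-(tert-butyldimethylsilyloxy)-4-(3,4-dimethoxyphenyl)-3-[(3,4,5-trimethoxybenzyloxy)methyl]butanoate (C2 epimers) | COC(=O)C(N)[C@@H]([C@H](O[Si](C)(C)C(C)(C)C)c1ccc(OC)c(OC)c1)COCc1cc(OC)c(OC)c(OC)c1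
F12 | step 6 | 3,4,5-trimethoxybenzyl 2,2,2-trichloroacetimidate | COc1cc(COC(=N)C(Cl)(Cl)Cl)cc(OC)c1OC
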